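Rings: A = tetrasubstituted benzene; B = 4-hydroxyphenyl on A; C = 4-hydroxyphenyl of the alkyne; D = 4-hydroxyphenyl on the central carbon (the exocyclic alkene carbon bonded to A and D); E = cyclohexadienone.
Cuts, in retrosynthetic order: four O-Si bonds. Then two bonds of ring E, ipso C to ortho CH (the ring-closing one) and ortho' CH to meta' CH, which leaves an ethynyl group on the central carbon (a tertiary propargylic alcohol) plus Danishefsky's diene. Then central C-ethynyl, central C-ring D, A-B, A-alkyne and A-CHO.
Enabling feature: the central carbon is conjugated both with the C=O of ring E (through the exocyclic C=C) and with the para oxygen of ring D. If ring E is pared down to its ipso and one ortho carbon (C≡CH), ring D alone still stabilises a cation at the central carbon. That cation is an O-silylated alkynyl p-quinone methide, a vinylogous ynone whose alkyne can accept a 1-methoxy-3-silyloxydiene.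
Helpers: the carbinol OH (leaving group), the OMe and OSiMe3 of the diene (regiocontrol, both lost in the event) and the silyl group on the ring D oxygen (activator, removed in the last step).
Forward: ring A is bought as a bromo-chloro benzyl alcohol and formylated between the halogens. Rings C, B and D are attached in that order, an acetylide is added, and ring E is built last from open-chain carbons, emerging at the dienone level together with the tetrasubstituted C=C.
Stereochemistry: the target has no stereocentre and ring E is symmetric about the exocyclic C=C; the two carbinol centres made on the way are racemic and are erased again.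

Key step: step 8

Assumption: the SMILES defines no axis, so rotation about the hindered aryl bonds is treated as free; the five starting materials are taken as catalogue items; TBS = tert-butyldimethylsilyl.

Step 1
Reactants: 1 (2-bromo-4-chlorophenyl)methanol
Product: 2 tert-butyl[(2-bromo-4-chlorobenzyl)oxy]dimethylsilane
Conditions: TBSCl, imidazole, CH2Cl2, rt
Reagents that add atoms: tert-butyldimethylsilyl chloride (TBSCl), CC(C)(C)[Si](C)(C)Cl
Why: Standard silyl ether formation removes the only acidic proton before the lithiation and installs a group that leaves together with the phenol silyl ethers at the end.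

Step 2
Reactants: 2 tert-butyl[(2-bromo-4-chlorobenzyl)oxy]dimethylsilane
Product: 4 2-bromo-6-chloro-3-[(TBS-oxy)methyl]benzaldehyde, via aryllithium 3 (not isolated)
Conditions: LiN(i-Pr)2 (LDA, 1.1 equiv), THF, -78 °C; DMF, -78 °C; H2O quench
Reagents that add atoms: N,N-dimethylformamide (DMF), CN(C)C=O
Why: Deprotonative ortho-lithiation takes the ring C-H flanked by Br and Cl, by far the most acidic one, the 2,6-dihaloaryllithium persists at -78 °C and has no drive for halogen migration, and DMF formylates it, as in the conversion of 1-bromo-3-chlorobenzene into 2-bromo-6-chlorobenzaldehyde.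

Step 3
Reactants: 4 2-bromo-6-chloro-3-[(TBS-oxy)methyl]benzaldehyde; 5 tert-butyl(4-ethynylphenoxy)dimethylsilane
Product: 6 6-chloro-3-[(TBS-oxy)methyl]-2-{[4-(TBS-oxy)phenyl]ethynyl}benzaldehyde
Conditions: PdCl2(PPh3)2 (5 mol %), CuI (5 mol %), Et3N, THF, 60 °C
Reagents that add atoms: none
Why: In this Sonogashira coupling zerovalent palladium carrying PPh3 inserts into the aldehyde-activated C-Br bond and leaves C-Cl untouched, so halogen identity rather than sterics fixes the site.

Step 4
Reactants: 6 6-chloro-3-[(TBS-oxy)methyl]-2-{[4-(TBS-oxy)phenyl]ethynyl}benzaldehyde; 7 [4-(TBS-oxy)phenyl]boronic acid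
Product: 8 4'-(TBS-oxy)-4-[(TBS-oxy)methyl]-3-{[4-(TBS-oxy)phenyl]ethynyl}biphenyl-2-carbaldehyde
Conditions: Pd(OAc)2 (3 mol %), SPhos (6 mol %), K3PO4, toluene (trace H2O), 80 °C
Reagents that add atoms: none
Why: Suzuki-Miyaura coupling of an ortho-formyl aryl chloride with only one flanking substituent is a well-established case for Pd(OAc)2/SPhos, and nearly anhydrous K3PO4 in toluene should spare the aryl silyl ethers.

Step 5
Reactants: 8 4'-(TBS-oxy)-4-[(TBS-oxy)methyl]-3-{[4-(TBS-oxy)phenyl]ethynyl}biphenyl-2-carbaldehyde; 9 (4-bromophenoxy)(tert-butyl)dimethylsilane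
Product: 11 racemic diaryl carbinol (ring A)(ring D-OTBS)CH-OH, via aryllithium 10 (not isolated)
Conditions: 9, n-BuLi, THF, -78 °C; then 8, -78 °C; H2O quench at -78 °C
Reagents that add atoms: none
Why: Bromine-lithium exchange followed by 1,2-addition of the aryllithium to the aldehyde is routine even for 2,6-disubstituted benzaldehydes, the cold quench keeps the alkoxide off the neighbouring alkyne, and the racemic carbinol centre is erased in step 6.

Step 6
Reactants: 11 racemic diaryl carbinol
Product: 12 diaryl ketone (ring A)-C(=O)-(ring D-OTBS)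
Conditions: Dess-Martin periodinane, CH2Cl2, rt
Reagents that add atoms: none
Why: Dess-Martin oxidation of a doubly benzylic secondary alcohol runs under near-neutral conditions that silyl ethers and the diarylalkyne tolerate.

Step 7
Reactants: 12 diaryl ketone
Product: 13 racemic 1-(ring A)-1-[4-(TBS-oxy)phenyl]prop-2-yn-1-ol
Conditions: HC≡CMgBr (3 equiv), LaCl3·2LiCl (30 mol %), THF, 0 °C to rt; H2O quench at 0 °C
Reagents that add atoms: ethynylmagnesium bromide, C#C[Mg]Br
Why: In this lanthanum-promoted 1,2-addition of an alkynyl Grignard reagent to a non-enolisable ketone, the rod-shaped sp nucleophile is the smallest carbon nucleophile available for a carbonyl group walled in by two ortho substituents, and the racemic centre is erased in step 8.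

Step 8
Reactants: 13 racemic tertiary propargylic alcohol; 14 Danishefsky's diene, (E)-1-methoxy-3-(trimethylsilyloxy)buta-1,3-diene
Product: 17 tetra-O-TBS-selaginellin, via propargylic cation 15 (not isolated), via allenyl enone 16 (not isolated)
Conditions: Sc(OTf)3 (10 mol %), 14 (2.5 equiv), 4 Å molecular sieves, CH2Cl2, -40 to 0 °C; aq NaHCO3 work-up
Reagents that add atoms: none
Why: Proposed new method: Sc(OTf)3 ionises the tertiary propargylic alcohol to cation 15, whose charge is carried by the para oxygen of ring D, so that 15 is the O-silylated form of an alkynyl p-quinone methide, a vinylogous ynone with its accessible electrophilic site at the terminal alkyne carbon. The nucleophilic CH2 terminus of 14 bonds to that carbon (1,8-addition) to give allene 16 after silyl transfer to the departed hydroxide, and the central allene carbon, pushed by ring D, then attacks the scandium-bound beta-methoxy enone at its CH(OMe) carbon, which closes ring E by forming its ipso C to ortho CH bond; expulsion of methoxide from the enolate and loss of a proton from the ring CH2 deliver the cross-conjugated dienone and the exocyclic C=C directly. The closest known reaction types are the Diels-Alder/aromatisation of Danishefsky's diene with terminal ynones to 4-acylphenols, the acid-catalysed 1,8-addition of carbon nucleophiles to alkynyl p-quinone methides generated in situ from propargylic alcohols (which stops at the tetrasubstituted allene) and ionic Diels-Alder reactions of allyl and allenyl cations; new is the use of the propargylic cation as the two-carbon partner so that both bond formations run in one flask to a quinone methide. The single ring closes in a 6-endo-trig mode with respect to the enone C=C, equivalently as the lagging second bond of an asynchronous (4+2) cycloaddition in which the s-cis diene geometry already holds the two ends together. No stereocentre is created and ring E is symmetric about the exocyclic double bond, so no stereocontrol is needed. The step needs gamma over alpha attack on the cation, secured by the two ortho substituents of ring A that wall in the central carbon; the para relation of C=O and central carbon, secured by the polarity match between the diene CH2 terminus and the cationic alkyne terminus; and capture by the diene ahead of Friedel-Crafts closure onto ring B, secured by low temperature, the high nucleophilicity of the diene and the fact that the ring B position within reach is meta to its silyloxy group.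

Step 9
Reactants: 17 tetra-O-TBS-selaginellin
Product: 18 selaginellin
Conditions: Bu4NF (6 equiv), AcOH (6 equiv), THF, 0 °C to rt; pH 6 phosphate buffer work-up
Reagents that add atoms: none
Why: Fluoride-mediated cleavage removes all four silyl ethers at once, the AcOH buffer keeps alkoxide and phenoxide concentrations low so that the benzylic oxygen should not add to the neighbouring alkyne, and the neutral quinone methide is recovered on the buffered work-up.

Compound list
1 | (2-bromo-4-chlorophenyl)methanol | OCc1ccc(Cl)cc1Br | starting material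
2 | tert-butyl[(2-bromo-4-chlorobenzyl)oxy]dimethylsilane | CC(C)(C)[Si](C)(C)OCc1ccc(Cl)cc1Br | intermediate
3 | {2-bromo-6-chloro-3-[(TBS-oxy)methyl]phenyl}lithium (not isolated) | CC(C)(C)[Si](C)(C)OCc1ccc(Cl)c([Li])c1Br | intermediate
4 | 2-bromo-6-chloro-3-[(TBS-oxy)methyl]benzaldehyde | CC(C)(C)[Si](C)(C)OCc1ccc(Cl)c(C=O)c1Br | intermediate
5 | tert-butyl(4-ethynylphenoxy)dimethylsilane | C#Cc1ccc(O[Si](C)(C)C(C)(C)C)cc1 | starting material
6 | 6-chloro-3-[(TBS-oxy)methyl]-2-{[4-(TBS-oxy)phenyl]ethynyl}benzaldehyde | CC(C)(C)[Si](C)(C)OCc1ccc(Cl)c(C=O)c1C#Cc1ccc(O[Si](C)(C)C(C)(C)C)cc1 | intermediate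
7 | [4-(TBS-oxy)phenyl]boronic acid | OB(O)c1ccc(O[Si](C)(C)C(C)(C)C)cc1 | starting material
8 | 4'-(TBS-oxy)-4-[(TBS-oxy)methyl]-3-{[4-(TBS-oxy)phenyl]ethynyl}biphenyl-2-carbaldehyde | CC(C)(C)[Si](C)(C)OCc1ccc(-c2ccc(O[Si](C)(C)C(C)(C)C)cc2)c(C=O)c1C#Cc1ccc(O[Si](C)(C)C(C)(C)C)cc1 | intermediate
9 | (4-bromophenoxy)(tert-butyl)dimethylsilane | Brc1ccc(O[Si](C)(C)C(C)(C)C)cc1 | starting material
10 | [4-(TBS-oxy)phenyl]lithium (not isolated) | [Li]c1ccc(O[Si](C)(C)C(C)(C)C)cc1 | intermediate
11 | racemic {4'-(TBS-oxy)-4-[(TBS-oxy)methyl]-3-{[4-(TBS-oxy)phenyl]ethynyl}biphenyl-2-yl}[4-(TBS-oxy)phenyl]methanol | CC(C)(C)[Si](C)(C)OCc1ccc(-c2ccc(O[Si](C)(C)C(C)(C)C)cc2)c(C(O)c2ccc(O[Si](C)(C)C(C)(C)C)cc2)c1C#Cc1ccc(O[Si](C)(C)C(C)(C)C)cc1 | intermediate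
12 | {4'-(TBS-oxy)-4-[(TBS-oxy)methyl]-3-{[4-(TBS-oxy)phenyl]ethynyl}biphenyl-2-yl}[4-(TBS-oxy)phenyl]methanone | CC(C)(C)[Si](C)(C)OCc1ccc(-c2ccc(O[Si](C)(C)C(C)(C)C)cc2)c(C(=O)c2ccc(O[Si](C)(C)C(C)(C)C)cc2)c1C#Cc1ccc(O[Si](C)(C)C(C)(C)C)cc1 | intermediate
13 | racemic 1-{4'-(TBS-oxy)-4-[(TBS-oxy)methyl]-3-{[4-(TBS-oxy)phenyl]ethynyl}biphenyl-2-yl}-1-[4-(TBS-oxy)phenyl]prop-2-yn-1-ol | CC(C)(C)[Si](C)(C)OCc1ccc(-c2ccc(O[Si](C)(C)C(C)(C)C)cc2)c(C(O)(C#C)c2ccc(O[Si](C)(C)C(C)(C)C)cc2)c1C#Cc1ccc(O[Si](C)(C)C(C)(C)C)cc1 | intermediate
14 | Danishefsky's diene, (E)-1-methoxy-3-(trimethylsilyloxy)buta-1,3-diene | CO/C=C/C(=C)O[Si](C)(C)C | starting material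
15 | propargylic cation derived from 13 (O-silylated alkynyl p-quinone methide, not isolated) | CC(C)(C)[Si](C)(C)OCc1ccc(-c2ccc(O[Si](C)(C)C(C)(C)C)cc2)c([C+](C#C)c2ccc(O[Si](C)(C)C(C)(C)C)cc2)c1C#Cc1ccc(O[Si](C)(C)C(C)(C)C)cc1 | intermediate
16 | racemic (E)-1-methoxy-7-(ring A aryl)-7-[4-(TBS-oxy)phenyl]hepta-1,5,6-trien-3-one (not isolated) | CC(C)(C)[Si](C)(C)OCc1ccc(-c2ccc(O[Si](C)(C)C(C)(C)C)cc2)c(C(=C=CCC(=O)/C=C/OC)c2ccc(O[Si](C)(C)C(C)(C)C)cc2)c1C#Cc1ccc(O[Si](C)(C)C(C)(C)C)cc1 | intermediate
17 | tetra-O-TBS-selaginellin, 4-{(ring A aryl)[4-(TBS-oxy)phenyl]methylidene}cyclohexa-2,5-dien-1-one | CC(C)(C)[Si](C)(C)OCc1ccc(-c2ccc(O[Si](C)(C)C(C)(C)C)cc2)c(C(=C2C=CC(=O)C=C2)c2ccc(O[Si](C)(C)C(C)(C)C)cc2)c1C#Cc1ccc(O[Si](C)(C)C(C)(C)C)cc1 | intermediate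
18 | selaginellin | O=C1C=CC(=C(c2ccc(O)cc2)c2c(-c3ccc(O)cc3)ccc(CO)c2C#Cc2ccc(O)cc2)C=C1 | target

Total step count: 9. Longest linear sequence: 9 steps (1 to 18).

Steps most likely to fail

Step 8 (Proposed new method).
- The cation may be lost before the diene reaches it, by Friedel-Crafts closure onto ring B or by Meyer-Schuster-type hydration with adventitious water.
- The diene may be used up by protodesilylation.
- The sequence may halt after the first C-C bond. The allene forms an enyne-allene unit with the alkyne on ring A, so it can then drift into thermal Myers-Saito or C2-C6 biradical cyclisation, or into conjugation with the ketone.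
- Fallback (known chemistry; ring E is brought in as a preformed arene): it sets out from ketone 12. Aryllithium 10 is added in THF at -78 to 0 °C to give the bis[4-(TBS-oxy)phenyl](ring A aryl)methanol F1. Bu4NF/AcOH in THF then removes its five silyl groups, and the freed bis(4-hydroxyphenyl)carbinol loses water on a mildly acidic work-up. The route is rejoined at 18.

Step 7.
- 1,2-Addition to a carbonyl group twisted between two ortho substituents may be too slow. On forcing, the magnesium alkoxide may add across the neighbouring alkyne.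
- Fallback (reversed order of bond formation at the central carbon): it sets out from aldehyde 8. HC≡CMgBr in THF at 0 °C gives the secondary propargylic alcohol F2. Dess-Martin oxidation gives the terminal ynone F3, whose carbonyl group has a rod-like substituent on one side. The weakly basic dichloro[4-(TBS-oxy)phenyl]cerium F4, made from 10 and CeCl3 in THF at -78 °C, then adds 1,2. The route is rejoined at 13.

Step 3.
- Oxidative addition and transmetalation at a bromide flanked by two ortho groups may be so slow that copper-mediated oxidative homocoupling of the valuable alkyne takes over.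
- Fallback (the diarylalkyne is assembled in two couplings, so the hindered one uses a slim, cheap alkyne in excess): it sets out from 4. Sonogashira coupling with trimethylsilylacetylene (PdCl2(PPh3)2, CuI, Et3N, 60 °C) gives the trimethylsilylethynyl aldehyde F5. K2CO3 in MeOH gives the terminal alkyne F6; only the alkyl silyl ether is present at this stage. An unhindered Sonogashira coupling with tert-butyl(4-iodophenoxy)dimethylsilane at rt rejoins the route at 6.

Further compounds
F1 | step 8 | {4'-(TBS-oxy)-4-[(TBS-oxy)methyl]-3-{[4-(TBS-oxy)phenyl]ethynyl}biphenyl-2-yl}bis[4-(TBS-oxy)phenyl]methanol | CC(C)(C)[Si](C)(C)OCc1ccc(-c2ccc(O[Si](C)(C)C(C)(C)C)cc2)c(C(O)(c2ccc(O[Si](C)(C)C(C)(C)C)cc2)c2ccc(O[Si](C)(C)C(C)(C)C)cc2)c1C#Cc1ccc(O[Si](C)(C)C(C)(C)C)cc1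
F2 | step 7 | racemic 1-{4'-(TBS-oxy)-4-[(TBS-oxy)methyl]-3-{[4-(TBS-oxy)phenyl]ethynyl}biphenyl-2-yl}prop-2-yn-1-ol | CC(C)(C)[Si](C)(C)OCc1ccc(-c2ccc(O[Si](C)(C)C(C)(C)C)cc2)c(C(O)C#C)c1C#Cc1ccc(O[Si](C)(C)C(C)(C)C)cc1
F3 | step 7 | 1-{4'-(TBS-oxy)-4-[(TBS-oxy)methyl]-3-{[4-(TBS-oxy)phenyl]ethynyl}biphenyl-2-yl}prop-2-yn-1-one | CC(C)(C)[Si](C)(C)OCc1ccc(-c2ccc(O[Si](C)(C)C(C)(C)C)cc2)c(C(=O)C#C)c1C#Cc1ccc(O[Si](C)(C)C(C)(C)C)cc1
F4 | step 7 | dichloro[4-(TBS-oxy)phenyl]cerium | Cl[Ce](Cl)c1ccc(O[Si](C)(C)C(C)(C)C)cc1
F5 | step 3 | 6-chloro-3-[(TBS-oxy)methyl]-2-[(trimethylsilyl)ethynyl]benzaldehyde | CC(C)(C)[Si](C)(C)OCc1ccc(Cl)c(C=O)c1C#C[Si](C)(C)C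
F6 | step 3 | 6-chloro-2-ethynyl-3-[(TBS-oxy)methyl]benzaldehyde | CC(C)(C)[Si](C)(C)OCc1ccc(Cl)c(C=O)c1C#C
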